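**Plan**
- Target: (2S)-7,4'-dihydroxy-6,8-diprenylflavanone. The retrosynthesis cuts, in order, C3–C4 of ring C (as a C3=C4 silyl enol ether), the O1–C2 ether bond, and the two aryl–prenyl bonds at C8 and C6.
- Enabling feature: C3–C4 joins C2 (which carries O1 and ring B) to the C4 carbonyl on C4a of ring A. Written as C3=C4, it splits ring C into a vinyl group on the O1–C2 ether and a 1-silyloxyvinyl group on C4a, two terminal olefins held ortho to each other on ring A.
- Forward: ring A (resacetophenone) takes up the C8 and C6 prenyl groups by two O-(1,1-dimethylallyl)ation/Claisen cycles. Ring B enters as a cinnamyl carbonate and is joined at O1–C2. Ring C is closed last by metathesis and then unmasked.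
- Stereochemistry: the only stereocentre, C2 (S), is set in the iridium–phosphoramidite branched allylic etherification (step 10) and carried through unchanged.

Key step: step 12

Abbreviations: prenyl = 3-methylbut-2-enyl; TBS = tert-butyldimethylsilyl.
Assumption: the first Claisen shift (step 3) is taken to end at C3 of the acetophenone; a C5 isomer, if formed, is carried along, because steps 4 and 5 turn both isomers into the same compound 10.

**Step 1**
Reactants: 1 2-methylbut-3-en-2-ol
Product: 3 tert-butyl 2-methylbut-3-en-2-yl carbonate, via lithium 2-methylbut-3-en-2-olate 2 (not isolated)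
Conditions: n-BuLi (1.05 equiv), THF, −78 to 0 °C; then Boc2O (1.1 equiv), 0 °C to rt
Reagents that add atoms: di-tert-butyl dicarbonate, CC(C)(C)OC(=O)OC(=O)OC(C)(C)C
Why: Alkoxycarbonylation of the lithium alkoxide by Boc2O is the standard route to tertiary allylic tert-butyl carbonates; no stereocentre is formed.

**Step 2**
Reactants: 4 1-(2,4-dihydroxyphenyl)ethanone (resacetophenone); 3 tert-butyl 2-methylbut-3-en-2-yl carbonate
Product: 5 1-[2-hydroxy-4-(2-methylbut-3-en-2-yloxy)phenyl]ethanone
Conditions: 3 (1.2 equiv), Pd(PPh3)4 (2 mol%), THF, 0–5 °C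
Reagents that add atoms: none
Why: Tsuji–Trost O-allylation, in which zerovalent palladium ionises 3 with loss of CO2 and the non-chelated, more acidic 4-hydroxyl attacks the more substituted allyl terminus under kinetic control at low temperature, while the 2-hydroxyl stays locked in its hydrogen bond to the ketone; no stereocentre is formed.

**Step 3**
Reactants: 5 1-[2-hydroxy-4-(2-methylbut-3-en-2-yloxy)phenyl]ethanone
Product: 7 1-(2,4-dihydroxy-3-prenylphenyl)ethanone, via ortho-dienone 6 (not isolated)
Conditions: PhNEt2, 140 °C, Ar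
Reagents that add atoms: none
Why: Aromatic Claisen rearrangement, whose [3,3] shift turns the 1,1-dimethylallyl ether into a linear prenyl group on the ortho carbon between the two oxygens, after which dienone 6 re-aromatises by enolisation so that no stereocentre remains.

**Step 4**
Reactants: 7 1-(2,4-dihydroxy-3-prenylphenyl)ethanone; 3 tert-butyl 2-methylbut-3-en-2-yl carbonate
Product: 8 1-[2-hydroxy-4-(2-methylbut-3-en-2-yloxy)-3-prenylphenyl]ethanone
Conditions: 3 (1.5 equiv), Pd(PPh3)4 (3 mol%), THF, 0–5 °C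
Reagents that add atoms: none
Why: The same Tsuji–Trost O-allylation as in step 2 should again select the free 4-hydroxyl and the tertiary allyl terminus, the low temperature keeping the kinetic tertiary ether from equilibrating to the linear one; no stereocentre is formed.

**Step 5**
Reactants: 8 1-[2-hydroxy-4-(2-methylbut-3-en-2-yloxy)-3-prenylphenyl]ethanone
Product: 10 1-(2,4-dihydroxy-3,5-diprenylphenyl)ethanone, via ortho-dienone 9 (not isolated)
Conditions: PhNEt2, 140 °C, Ar
Reagents that add atoms: none
Why: Aromatic Claisen rearrangement to C5, the only free ortho position, delivers the second prenyl group with allyl inversion, followed by enolisation of dienone 9; no stereocentre remains.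

**Step 6**
Reactants: 10 1-(2,4-dihydroxy-3,5-diprenylphenyl)ethanone
Product: 11 1-[4-(TBS-oxy)-2-hydroxy-3,5-diprenylphenyl]ethanone
Conditions: TBSCl (1.1 equiv), imidazole (2.2 equiv), DMF, 0 °C to rt
Reagents that add atoms: tert-butyldimethylsilyl chloride, CC(C)(C)[Si](C)(C)Cl
Why: Phenol silylation should be selective for the 4-hydroxyl because the 2-hydroxyl is deactivated by its hydrogen bond to the acetyl group, leaving it free as the nucleophile for step 10.

**Step 7**
Reactants: 12 methyl (E)-3-(4-hydroxyphenyl)prop-2-enoate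
Product: 13 methyl (E)-3-[4-(TBS-oxy)phenyl]prop-2-enoate
Conditions: TBSCl (1.2 equiv), imidazole (2.5 equiv), DMF, rt
Reagents that add atoms: tert-butyldimethylsilyl chloride, CC(C)(C)[Si](C)(C)Cl
Why: Routine phenol silylation masks the future 4'-hydroxyl with a group that the final fluoride treatment removes.

**Step 8**
Reactants: 13 methyl (E)-3-[4-(TBS-oxy)phenyl]prop-2-enoate
Product: 14 (E)-3-[4-(TBS-oxy)phenyl]prop-2-en-1-ol
Conditions: i-Bu2AlH (2.3 equiv), CH2Cl2, −78 °C; aq. potassium sodium tartrate
Reagents that add atoms: none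
Why: 1,2-Reduction of the cinnamate by the aluminium hydride at low temperature gives the cinnamyl alcohol with the E olefin and the aryl silyl ether intact.

**Step 9**
Reactants: 14 (E)-3-[4-(TBS-oxy)phenyl]prop-2-en-1-ol
Product: 15 (E)-3-[4-(TBS-oxy)phenyl]prop-2-enyl methyl carbonate
Conditions: ClCO2Me (1.5 equiv), pyridine (2 equiv), CH2Cl2, 0 °C
Reagents that add atoms: methyl chloroformate, COC(=O)Cl
Why: O-Acylation of the primary allylic alcohol gives the linear carbonate that serves as the ionisable partner for the allylic substitution.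

**Step 10**
Reactants: 11 1-[4-(TBS-oxy)-2-hydroxy-3,5-diprenylphenyl]ethanone; 15 (E)-3-[4-(TBS-oxy)phenyl]prop-2-enyl methyl carbonate
Product: 17 1-[4-(TBS-oxy)-2-{(1S)-1-[4-(TBS-oxy)phenyl]prop-2-enyloxy}-3,5-diprenylphenyl]ethanone, via lithium phenoxide 16 (not isolated)
Conditions: LiN(SiMe3)2 (1.0 equiv), THF, 0 °C; then 15 (1.3 equiv), [Ir(cod)Cl]2 (2 mol%), (Sa,Sc,Sc)-O,O'-(1,1'-binaphthyl-2,2'-diyl) N,N-bis(1-phenylethyl)phosphoramidite (4 mol%, complex pre-activated with n-PrNH2), THF, 50 °C
Reagents that add atoms: none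
Why: Iridium-catalysed asymmetric allylic etherification, in which the cyclometalated iridium–phosphoramidite complex ionises the linear carbonate and the phenoxide attacks the aryl-substituted allyl terminus anti to the metal, so the branched ether forms and the ligand antipode fixes the new O-bearing stereocentre as S (the (Sa,Sc,Sc) ligand is the one the accepted facial model assigns to this sense).

**Step 11**
Reactants: 17 1-[4-(TBS-oxy)-2-{(1S)-1-[4-(TBS-oxy)phenyl]prop-2-enyloxy}-3,5-diprenylphenyl]ethanone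
Product: 18 (1S)-1-[4-(TBS-oxy)phenyl]prop-2-enyl 3-(TBS-oxy)-2,4-diprenyl-6-[1-(TBS-oxy)ethenyl]phenyl ether
Conditions: TBSOTf (1.3 equiv), Et3N (3 equiv), CH2Cl2, −78 to 0 °C; Et3N-deactivated silica
Reagents that add atoms: tert-butyldimethylsilyl trifluoromethanesulfonate, CC(C)(C)[Si](C)(C)OS(=O)(=O)C(F)(F)F
Why: Soft enolisation of the aryl methyl ketone by silyl triflate and amine gives the 1-silyloxyvinyl arene, while low temperature and excess amine should keep the ionisable benzylic allylic ether and its stereocentre intact.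

**Step 12**
Reactants: 18 (1S)-1-[4-(TBS-oxy)phenyl]prop-2-enyl 3-(TBS-oxy)-2,4-diprenyl-6-[1-(TBS-oxy)ethenyl]phenyl ether
Product: 19 (2S)-4,7-bis(TBS-oxy)-2-[4-(TBS-oxy)phenyl]-6,8-diprenyl-2H-chromene
Conditions: second-generation Grubbs catalyst (H2IMes)(PCy3)Cl2Ru=CHPh (10 mol% in two portions), 1,4-benzoquinone (10 mol%), degassed toluene (0.005 M), 50 °C, dark, Ar sparge
Reagents that add atoms: none
Why: Ring-closing olefin metathesis: the ruthenium benzylidene exchanges onto the monosubstituted vinyl group at C2, the new alkylidene adds [2+2] to the 1,1-disubstituted silyl enol ether on C4a, and cycloreversion releases the C3=C4 enol ether and Ru=CH2, which carries the chain with loss of ethene. The closest known reaction type is ring-closing metathesis of olefinic silyl enol ethers to cyclic silyl enol ethers and of ortho-alkenyl aryl allyl ethers to 2H-chromenes. Ring C closes as a six-membered pyran with the new double bond endocyclic, the two termini being held ortho on ring A across O1–C8a–C4a. No stereocentre is formed, and the C2 centre from step 10 takes no part in the bond reorganisation. The step needs six-membered closure onto the enol ether to beat seven-membered closure onto the C8 prenyl olefin and cross-metathesis of the prenyl groups; this rests on the slow reaction of trisubstituted olefins, the kinetic advantage of the six-membered ring, high dilution and removal of ethene. Darkness, 50 °C and benzoquinone as hydride scavenger guard C2 against electrocyclic opening of the 2H-chromene and against migration of the vinyl double bond.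

**Step 13**
Reactants: 19 (2S)-4,7-bis(TBS-oxy)-2-[4-(TBS-oxy)phenyl]-6,8-diprenyl-2H-chromene
Product: 20 (2S)-7-hydroxy-2-(4-hydroxyphenyl)-6,8-diprenylchroman-4-one
Conditions: Bu4NF (3.6 equiv), AcOH (4 equiv), THF, 0 °C
Reagents that add atoms: none
Why: Fluoride-induced desilylation cleaves both aryl silyl ethers and the silyl enol ether, and the acetic acid buffer protonates the phenoxides and the C4 enolate as they form, so the ketone appears without the basic conditions that would open ring C by E1cB elimination and scramble C2.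

**Compound list**
1 | 2-methylbut-3-en-2-ol | C=CC(C)(C)O | starting material
2 | lithium 2-methylbut-3-en-2-olate | C=CC(C)(C)[O-].[Li+] | intermediate
3 | tert-butyl 2-methylbut-3-en-2-yl carbonate | C=CC(C)(C)OC(=O)OC(C)(C)C | intermediate
4 | 1-(2,4-dihydroxyphenyl)ethanone (resacetophenone) | CC(=O)c1ccc(O)cc1O | starting material
5 | 1-[2-hydroxy-4-(2-methylbut-3-en-2-yloxy)phenyl]ethanone | CC(=O)c1ccc(OC(C)(C)C=C)cc1O | intermediate
6 | 4-acetyl-5-hydroxy-6-prenylcyclohexa-2,4-dien-1-one (ortho-dienone, racemic) | CC(=O)C1=C(O)C(CC=C(C)C)C(=O)C=C1 | intermediate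
7 | 1-(2,4-dihydroxy-3-prenylphenyl)ethanone | CC(=O)c1ccc(O)c(CC=C(C)C)c1O | intermediate
8 | 1-[2-hydroxy-4-(2-methylbut-3-en-2-yloxy)-3-prenylphenyl]ethanone | CC(=O)c1ccc(OC(C)(C)C=C)c(CC=C(C)C)c1O | intermediate
9 | 4-acetyl-3-hydroxy-2,6-diprenylcyclohexa-2,4-dien-1-one (ortho-dienone, racemic) | CC(=O)C1=CC(CC=C(C)C)C(=O)C(CC=C(C)C)=C1O | intermediate
10 | 1-(2,4-dihydroxy-3,5-diprenylphenyl)ethanone | CC(=O)c1cc(CC=C(C)C)c(O)c(CC=C(C)C)c1O | intermediate
11 | 1-[4-(TBS-oxy)-2-hydroxy-3,5-diprenylphenyl]ethanone | CC(=O)c1cc(CC=C(C)C)c(O[Si](C)(C)C(C)(C)C)c(CC=C(C)C)c1O | intermediate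
12 | methyl (E)-3-(4-hydroxyphenyl)prop-2-enoate | COC(=O)/C=C/c1ccc(O)cc1 | starting material
13 | methyl (E)-3-[4-(TBS-oxy)phenyl]prop-2-enoate | COC(=O)/C=C/c1ccc(O[Si](C)(C)C(C)(C)C)cc1 | intermediate
14 | (E)-3-[4-(TBS-oxy)phenyl]prop-2-en-1-ol | OC/C=C/c1ccc(O[Si](C)(C)C(C)(C)C)cc1 | intermediate
15 | (E)-3-[4-(TBS-oxy)phenyl]prop-2-enyl methyl carbonate | COC(=O)OC/C=C/c1ccc(O[Si](C)(C)C(C)(C)C)cc1 | intermediate
16 | lithium 6-acetyl-3-(TBS-oxy)-2,4-diprenylphenolate | CC(=O)c1cc(CC=C(C)C)c(O[Si](C)(C)C(C)(C)C)c(CC=C(C)C)c1[O-].[Li+] | intermediate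
17 | 1-[4-(TBS-oxy)-2-{(1S)-1-[4-(TBS-oxy)phenyl]prop-2-enyloxy}-3,5-diprenylphenyl]ethanone | C=C[C@@H](c1ccc(O[Si](C)(C)C(C)(C)C)cc1)Oc1c(C(C)=O)cc(CC=C(C)C)c(O[Si](C)(C)C(C)(C)C)c1CC=C(C)C | intermediate
18 | (1S)-1-[4-(TBS-oxy)phenyl]prop-2-enyl 3-(TBS-oxy)-2,4-diprenyl-6-[1-(TBS-oxy)ethenyl]phenyl ether | C=C[C@@H](c1ccc(O[Si](C)(C)C(C)(C)C)cc1)Oc1c(C(=C)O[Si](C)(C)C(C)(C)C)cc(CC=C(C)C)c(O[Si](C)(C)C(C)(C)C)c1CC=C(C)C | intermediate
19 | (2S)-4,7-bis(TBS-oxy)-2-[4-(TBS-oxy)phenyl]-6,8-diprenyl-2H-chromene | CC(C)=CCc1cc2c(c(CC=C(C)C)c1O[Si](C)(C)C(C)(C)C)O[C@H](c1ccc(O[Si](C)(C)C(C)(C)C)cc1)C=C2O[Si](C)(C)C(C)(C)C | intermediate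
20 | (2S)-7-hydroxy-2-(4-hydroxyphenyl)-6,8-diprenylchroman-4-one | CC(C)=CCc1cc2c(c(CC=C(C)C)c1O)O[C@H](c1ccc(O)cc1)CC2=O | target

**Step count**
Total: 13 steps. Longest linear sequence: 10 steps (1 → 3 → 5 → 7 → 8 → 10 → 11 → 17 → 18 → 19 → 20), 9 of them from resacetophenone 4.

**Steps most likely to fail**

Step 12. The alkylidene formed at the C2 vinyl group may close onto the C8 prenyl olefin (seven-membered ring, loss of isobutene) or exchange with the prenyl groups faster than it engages the hindered enol ether; hydride-induced migration of the vinyl double bond would also erase C2. The fallback gives up the metathesis and forms the C2–aryl bond instead. It sets out from 11. Condensation with Me2NCH(OMe)2 (toluene, 90 °C) should give (E)-1-[4-(TBS-oxy)-2-hydroxy-3,5-diprenylphenyl]-3-(dimethylamino)prop-2-en-1-one F1. Warming F1 in AcOH should close it, with loss of dimethylamine, to 7-(TBS-oxy)-6,8-diprenyl-4H-chromen-4-one F2. Asymmetric conjugate addition of 4-(TBS-oxy)phenylboronic acid then sets C2, using Pd(OCOCF3)2, the tert-butyl pyridine-oxazoline ligand antipode that leads to 2S, NH4PF6 and H2O in ClCH2CH2Cl at 60 °C, and gives (2S)-7-(TBS-oxy)-2-[4-(TBS-oxy)phenyl]-6,8-diprenylchroman-4-one F3. The buffered fluoride treatment of step 13 returns the route at 20.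

Step 10. Attack of the crowded, ketone-chelated phenoxide on the allyl–iridium intermediate may be too slow, so that methoxide competes or the branched ether is re-ionised and drifts to the linear isomer with loss of enantiomeric purity. The fallback tethers nucleophile and electrophile and sets out from 14 and 11. Alcohol 14 and 1,1'-carbonyldiimidazole (CH2Cl2, rt) should give (E)-3-[4-(TBS-oxy)phenyl]prop-2-enyl imidazole-1-carboxylate F4. F4 acylates phenol 11 (catalytic DBU, MeCN) to the mixed carbonate 2-acetyl-5-(TBS-oxy)-4,6-diprenylphenyl (E)-3-[4-(TBS-oxy)phenyl]prop-2-enyl carbonate F5. The same [Ir(cod)Cl]2–phosphoramidite catalyst (THF, rt) then ionises F5, CO2 leaves, and the lithium-free phenoxide collapses within the ion pair onto the benzylic allyl terminus (decarboxylative allylic etherification). The route is rejoined at 17.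

Step 4. With the 4-hydroxyl now flanked by a prenyl group, attack at the tertiary allyl terminus may be slow, and the palladium may equilibrate the tertiary ether to the linear prenyl ether, which would deliver a 1,1-dimethylallyl group to carbon in step 5. The fallback sets out from 7 and uses a propargyl unit that cannot isomerise in this way. Copper-catalysed propargylic etherification with 3-chloro-3-methylbut-1-yne (CuCl2·2H2O cat., DBU, MeCN, 0 °C) should give 1-[2-hydroxy-4-(2-methylbut-3-yn-2-yloxy)-3-prenylphenyl]ethanone F6. Semihydrogenation (H2, Lindlar catalyst, that is Pd/CaCO3 poisoned with Pb(OAc)2, quinoline, EtOAc) rejoins the route at 8.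

**Further compounds**
F1 | step 12 | (E)-1-[4-(TBS-oxy)-2-hydroxy-3,5-diprenylphenyl]-3-(dimethylamino)prop-2-en-1-one | CN(C)/C=C/C(=O)c1cc(CC=C(C)C)c(O[Si](C)(C)C(C)(C)C)c(CC=C(C)C)c1O
F2 | step 12 | 7-(TBS-oxy)-6,8-diprenyl-4H-chromen-4-one | O=c1ccoc2c(CC=C(C)C)c(O[Si](C)(C)C(C)(C)C)c(CC=C(C)C)cc12
F3 | step 12 | (2S)-7-(TBS-oxy)-2-[4-(TBS-oxy)phenyl]-6,8-diprenylchroman-4-one | CC(C)=CCc1cc2c(c(CC=C(C)C)c1O[Si](C)(C)C(C)(C)C)O[C@H](c1ccc(O[Si](C)(C)C(C)(C)C)cc1)CC2=O
F4 | step 10 | (E)-3-[4-(TBS-oxy)phenyl]prop-2-enyl imidazole-1-carboxylate | O=C(OC/C=C/c1ccc(O[Si](C)(C)C(C)(C)C)cc1)n1ccnc1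
F5 | step 10 | 2-acetyl-5-(TBS-oxy)-4,6-diprenylphenyl (E)-3-[4-(TBS-oxy)phenyl]prop-2-enyl carbonate | CC(=O)c1cc(CC=C(C)C)c(O[Si](C)(C)C(C)(C)C)c(CC=C(C)C)c1OC(=O)OC/C=C/c1ccc(O[Si](C)(C)C(C)(C)C)cc1
F6 | step 4 | 1-[2-hydroxy-4-(2-methylbut-3-yn-2-yloxy)-3-prenylphenyl]ethanone | CC(=O)c1ccc(OC(C)(C)C#C)c(CC=C(C)C)c1O
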